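Ring A is built, not bought: it is cut into two three-carbon pieces. Its brominated carbons C4 and C6 lie 1,3 to each other, para and ortho to the C1 hydroxyl. This is the spacing of the two ester-bearing termini of a glutaconate, so carboxyl groups placed there act as placeholders that bromine displaces at the end. A single base-mediated cascade (addition–elimination, then Dieckmann-type acylation) forms C3–C4 and C1–C6, closes ring A and releases the C1 phenol next to the C2 aryl ether. The precursor is a push–pull acrylate: ester carbonyl as C1, ring B attached through oxygen at C2, and a dimethylamino-bearing methine as C3.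

Key step: step 3

Numbering used: ring A is C1 (OH), C2 (O-aryl), C3 (H), C4 (Br), C5 (H), C6 (Br); ring B is the 2,4-dibromophenyl group.
Remark on the chemistry: the target has no stereocentre. The alkene geometries of the open-chain intermediates are erased on aromatisation, so the uncyclised diene is drawn in the geometry that can close.

Step 1
Reactants: 1 2,4-dibromophenol; 2 ethyl bromoacetate
Product: 3 ethyl 2-(2,4-dibromophenoxy)acetate
Conditions: K2CO3, acetone, reflux
Reagents that add atoms: none
Why: Williamson ether synthesis, in which K2CO3 fully ionises the acidic dibromophenol and the phenoxide displaces the primary α-ester bromide by SN2, neither partner offering a competing site.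

Step 2
Reactants: 3 ethyl 2-(2,4-dibromophenoxy)acetate; 4 tert-butoxybis(dimethylamino)methane
Product: 5 ethyl (Z)-2-(2,4-dibromophenoxy)-3-(dimethylamino)acrylate
Conditions: 4 (1.5 equiv), toluene, 100–110 °C
Reagents that add atoms: none
Why: Aminomethylenation of an activated methylene with an aminal ester, in which thermal ionisation of 4 supplies tert-butoxide to deprotonate the OCH2 group and a formamidinium ion to trap the enolate, and loss of Me2NH gives the push–pull enamine with NMe2 trans to the ester; 4 is preferred to the dimethyl acetal of DMF because it copes with the weak CH acidity of aryloxyacetates and releases no methanol that could scramble the ethyl ester.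

Step 3
Reactants: 5 ethyl (Z)-2-(2,4-dibromophenoxy)-3-(dimethylamino)acrylate; 6 diethyl (E)-glutaconate
Product: 8 diethyl 5-(2,4-dibromophenoxy)-4-hydroxyisophthalate, via diene triester 7 (not isolated)
Conditions: 6 (1.2 equiv), NaOEt (2.2 equiv), EtOH, 0 °C; add 5, reflux under N2 sweep; then 1 M HCl
Reagents that add atoms: none
Why: NaOEt turns 6 into its symmetric, vinylogous-malonate anion, one ester-bearing terminus of which adds to the aminomethine carbon C3 of 5; E1cB expulsion of Me2NH, protonated by the ethanol solvent and boiled out of the mixture, makes the C3–C4 bond and gives diene triester 7. Base re-ionises 7 to a delocalised trienolate in which the C2=C3 and C4=C5 bonds lose their configurational hold, so the geometry with the C1 ester cis to C4 and C3 cis to C6, which 5 itself does not provide, is reached by rotation. The free terminus C6 then attacks the acrylate-derived ester carbonyl C1 in a 6-exo-trig Dieckmann-type Claisen closure (C1–C6 bond, ring A), ethoxide leaves, and enolisation to the sodium phenoxide of 8 is an irreversible aromatic sink that draws the preceding equilibria forward. The closest known chemistry is the base-mediated [3+3] benzannulation of glutaconate diesters with 1,3-dielectrophiles such as alkoxy- or aminomethylene carbonyl compounds, a Michael addition–elimination followed by intramolecular acylation. No stereocentre is created; regiochemistry is secured because the two nucleophilic termini of the anion are equivalent and its central carbon is a node, and because C1 is the only carbonyl that C6 can reach through a six-membered transition state, the ester on C4 offering only a four-membered ring. Complete deprotonation of 6 before 5 is added leaves no neutral glutaconate as Michael acceptor and so holds back its self-condensation, and the ethyl esters match the ethoxide base so that ester exchange is invisible.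

Step 4
Reactants: 8 diethyl 5-(2,4-dibromophenoxy)-4-hydroxyisophthalate
Product: 9 5-(2,4-dibromophenoxy)-4-hydroxyisophthalic acid
Conditions: NaOH (6 equiv), EtOH–H2O, reflux; then HCl to pH 1
Reagents that add atoms: sodium hydroxide, [Na+].[OH-]
Why: Saponification (BAc2), in which excess hydroxide at reflux cleaves both ethyl esters, heat being needed for the salicylate-type ester on C6 beside the phenoxide, while the diaryl ether and the aryl bromides are inert to aqueous base and acidification should precipitate the diacid.

Step 5
Reactants: 9 5-(2,4-dibromophenoxy)-4-hydroxyisophthalic acid
Product: 10 2,4-dibromo-6-(2,4-dibromophenoxy)phenol (target)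
Conditions: Br2 (2.05 equiv), NaOAc (4 equiv), AcOH–H2O, 20 to 50 °C
Reagents that add atoms: bromine, BrBr
Why: Bromodecarboxylation (ipso electrophilic substitution), in which the C1 hydroxyl directs bromine only to C4 and C6 because C2 carries the ether oxygen, each ipso attack giving a bromo-carboxy cyclohexadienone that rearomatises by losing CO2 from the acetate-buffered carboxylate, as in the conversion of salicylic and 4-hydroxybenzoic acids into bromophenols, while C3-H and C5-H (meta to OH) and the twice-brominated ring B are far less activated.

Compound list
1 | 2,4-dibromophenol | Oc1ccc(Br)cc1Br | starting material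
2 | ethyl bromoacetate | BrCC(=O)OCC | starting material
3 | ethyl 2-(2,4-dibromophenoxy)acetate | CCOC(=O)COc1ccc(Br)cc1Br | intermediate
4 | tert-butoxybis(dimethylamino)methane | CC(C)(C)OC(N(C)C)N(C)C | starting material
5 | ethyl (Z)-2-(2,4-dibromophenoxy)-3-(dimethylamino)acrylate | CCOC(=O)/C(Oc1ccc(Br)cc1Br)=C/N(C)C | intermediate
6 | diethyl (E)-glutaconate | CCOC(=O)/C=C/CC(=O)OCC | starting material
7 | triethyl (1E,3E)-1-(2,4-dibromophenoxy)penta-1,3-diene-1,3,5-tricarboxylate (diene triester, present as its sodium trienolate, geometry mobile, not isolated) | CCOC(=O)/C(Oc1ccc(Br)cc1Br)=C\C(C(=O)OCC)=C/CC(=O)OCC | intermediate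
8 | diethyl 5-(2,4-dibromophenoxy)-4-hydroxyisophthalate | CCOC(=O)c1cc(Oc2ccc(Br)cc2Br)c(O)c(C(=O)OCC)c1 | intermediate
9 | 5-(2,4-dibromophenoxy)-4-hydroxyisophthalic acid | OC(=O)c1cc(Oc2ccc(Br)cc2Br)c(O)c(C(=O)O)c1 | intermediate
10 | 2,4-dibromo-6-(2,4-dibromophenoxy)phenol | Oc1c(Br)cc(Br)cc1Oc1ccc(Br)cc1Br | target

Total step count: 5
Longest linear sequence: 5 steps (1 to 3 to 5 to 8 to 9 to 10)

Steps most likely to fail

**Step 3.**
- **Risk:** addition–elimination at the donor-stabilised, singly activated enamine carbon may be too slow. Self-condensation of the glutaconate and aminolysis of the esters by the released amine could then take over.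
- **Fallback:** it sets out from 6, 4 and 3 and returns at 8. The roles of the partners are exchanged, so that a strong nucleophile meets a strong electrophile. Diester 6 is aminomethylenated with 4 (toluene, 80 °C) to diethyl (2E,3E)-2-[(dimethylamino)methylidene]pent-3-enedioate F1, a non-enolisable acceptor activated by two conjugated esters. The lithium enolate of 3 is formed with LiN(SiMe3)2 in THF at −78 °C; this base is chosen to spare the acidic C–H between the two bromines of ring B. The enolate adds to the aminomethine carbon of F1 and Me2NH is lost, which gives the same delocalised anion as that derived from 7. On warming, with NaOEt in EtOH if needed, this anion should close to 8.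

**Step 5.**
- **Risk:** the exchange may stall after the first carboxyl group. The electron-rich ring may also be over-oxidised, either by further bromination to a bromodienone or by attack at the free ortho position of ring B.
- **Fallback:** it sets out from 9 and returns at 10. Loss of CO2 and bromination are separated. Heating 9 in quinoline at about 200 °C without metal should protodecarboxylate both the ortho- and the para-hydroxy acid functions to 2-(2,4-dibromophenoxy)phenol F2. Br2 (2 equiv) in AcOH at 0–20 °C then substitutes para and ortho to the hydroxyl, which outweighs the weakly donating aryloxy group, and gives 10.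

**Step 2.**
- **Risk:** condensation at the weakly acidic OCH2 group may be incomplete, and the moisture-sensitive aminal ester may decompose thermally on prolonged heating.
- **Fallback:** it sets out from 3 and returns at 5. Crossed Claisen formylation with ethyl formate and NaH in THF gives ethyl (E)-2-(2,4-dibromophenoxy)-3-hydroxyacrylate F3, the chelated enol of the formyl ester, handled as its sodium salt. Condensation with Me2NH·HCl in EtOH at room temperature should then give 5.

Further compounds
F1 | step 3 | diethyl (2E,3E)-2-[(dimethylamino)methylidene]pent-3-enedioate | CCOC(=O)/C=C/C(C(=O)OCC)=C\N(C)C
F2 | step 5 | 2-(2,4-dibromophenoxy)phenol | Oc1ccccc1Oc1ccc(Br)cc1Br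
F3 | step 2 | ethyl (E)-2-(2,4-dibromophenoxy)-3-hydroxyacrylate | CCOC(=O)/C(Oc1ccc(Br)cc1Br)=C\O
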